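Late times in an earlier run show how quickly target turns into over-reaction product, and I needed that figure for a batch flask and for two flasks with one reagent fed slowly.

| flask | starting material | second substrate | enzyme | remark | time |
|---|---|---|---|---|---|
| elm | 0.10 M | 0.20 M | 10 µM | run made earlier |  |
| maple | 0.14 M | 0.20 M | 10 µM | run made earlier |  |
| alder | 0.22 M | 0.20 M | 10 µM | run made earlier |  |
| theta | 0.10 M (fed, over 40 min) | 0.200 M | 10 µM | all else is in the flask from the start; the feed brings no volume worth counting | 1.5 h |
| beta | 0.10 M | 0.200 M (fed, over 40 min) | 10 µM | all else is in the flask from the start; the feed brings no volume worth counting | 1.5 h |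
| delta | 0.10 M | 0.200 M | 10 µM | everything together at the start | 1.5 h |

- elm (time / min: over-reaction product / %, target / %, starting material / %): 10.0: 0, 8, 78; 20.0: 3, 12, 59; 30.0: 7, 16, 45; 40.0: 10, 17, 35; 50.0: 11, 17, 24
- maple (time / min: over-reaction product / %, target / %, starting material / %): 20.0: 2, 10, 64; 40.0: 10, 16, 36; 60.0: 17, 16, 19; 80.0: 25, 12, 11; 120: 34, 9, 1
- alder (time / min: over-reaction product / %, target / %, starting material / %): 10.0: 4, 6, 77; 25.0: 5, 12, 54; 50.0: 10, 15, 30; 80.0: 18, 14, 13; 120: 27, 7, 0

(readings scatter by 1.5 percentage points)

- a reading or a percentage of target counts all its forms, free or not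

- the flask that comes out highest in amount of over-reaction product, in percent of the starting material charged; "all alike" if 1.5 percentage points covers them all (theta / beta / delta / all alike)
- amount of over-reaction product at the end, in percent of the starting material charged, theta
- amount of over-reaction product at the end, in percent of the starting material charged, beta
- amount of over-reaction product at the end, in percent of the starting material charged, delta

In the alder run, between 80.0 min and 120 min, over-reaction product rose by 9 percentage points while target averaged 10.5%. Mean target times elapsed time, divided by the gain in over-reaction product, is the target's first-order lifetime, which read 46.7 min, and the maple run read 46.7 min over the same interval. So 1.5 h is 1.93 lifetimes, and with this lifetime the over-reaction product at the end of a flask that starts without any is that count times the target averaged over the whole time.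

Delta has elm's recipe, so I continued elm from its last reading with target held at 17%, which gave me 25.6% for delta. To pass that estimate, a fed flask needed a mean target above 13.3%.

The forecast named delta as highest, with theta 19.5%, beta 15% and delta 25%, and it said of beta: “Starved early, more material goes down the side route”.

The flasks gave theta 24.7%, beta 38.9% and delta 27.9%, so beta came out highest. Divided by the lifetimes, the beta and delta figures ask for a mean target of 20.2% in beta, more than the 14.5% in delta, and beta held 24.8% target at the end of its feed.

    target → over-reaction product (k = 3.60 × 10⁻⁴ s⁻¹)
    starting material + enzyme ⇌ complex A (K = 380 M⁻¹, k = 440 M⁻¹ s⁻¹)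
    second substrate + enzyme ⇌ complex B (K = 160 M⁻¹, k = 450 M⁻¹ s⁻¹)
    complex B → enzyme + second product (k = 3.10 s⁻¹)
    enzyme + target ⇌ idle complex (K = 4.30 M⁻¹, k = 0.00860 M⁻¹ s⁻¹)
    complex A → enzyme + target (k = 4.80 s⁻¹)
    starting material → uncatalysed product (k = 2.70 × 10⁻⁴ s⁻¹)

A neighbour of beta was charged with 0.080 M of second substrate, all else held, and at 1.50 h it gave 49.7% over-reaction product and 16.7% target. The same 1.93 lifetimes turn that into a mean target of 25.8%, more than beta's 20.2% and more than the neighbour's own final target. The neighbour's uncatalysed product stood at 33.4%, against 42.8% in beta.

The data are simulated for substances that don't exist, and the scatter is random.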